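**Plan**
- Retrosynthesis: the C8 ester and the C1 ketal come off last; the butenolide is cut at C7=C11 (aldol condensation) and at the C6–O–C12 ester; the 4,5-epoxide is opened to a C4 carbinol and a C5 mesylate; the C3 and C8 carbonyls are then rejoined as a C3=C8 alkene.
- Feature: C3 and C8 lie 1,6 across the ten-membered ring, so a C3–C8 bond folds it into two six-membered rings. Ring A (C1, C2, C3, C8, C9, C10, with oxygen on C1 and methyl on C10) is the ring of 2-methylanisole, ring B (C3–C8) carries the C4 methyl and the C5/C6 oxygens, and C3–C8 is the ring-fusion bond.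
- Forward: ring B is annulated onto 2-methylanisole (two Friedel–Crafts acylations) and oxygenated, ring A is Birch-reduced and ketalised, and ozonolysis of C3=C8 opens both six-membered rings into the ten-membered ring; the oxirane and then the butenolide are closed on it.
- Stereochemistry: Shi epoxidation fixes C4 as a relay and hydroxyl-directed dihydroxylation copies it to C6. After the Birch step C4 and C5 are rebuilt by OsO4 anti to the C6 silyloxy group, and C5 is inverted on epoxide closure (trans epoxide). C8 comes from a CBS reduction. C10 has no controlling element and is set by separating the two epimers formed on ketalisation.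

Key step: step 17

Remark: locants C1–C13 are those of the target (C1 and C3 ketones, C4–C5 oxirane, C6 lactone carbinol, C7=C11, C8 ester carbinol, C10 methyl-bearing carbon, C12 lactone carbonyl, C13 acetoxymethyl) and are kept for the bicyclic intermediates.
Assumption: on alkene 8 the D-fructose-derived Shi ketone shows the facial preference of its spiro transition-state model; if it does not, its enantiomer is used.

Step 1
Reactants: 1 2-methylanisole; 2 succinic anhydride
Product: 3 4-(4-methoxy-3-methylphenyl)-4-oxobutanoic acid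
Conditions: AlCl3 (2.2 equiv), CH2Cl2, 0 °C to rt; aq. HCl
Reagents that add atoms: none
Why: Friedel–Crafts acylation by the anhydride–AlCl3 complex goes para to the methoxy group, the strongest director, so the ketone carbon (C7) is attached to the future C8.

Step 2
Reactants: 3 4-(4-methoxy-3-methylphenyl)-4-oxobutanoic acid
Product: 4 4-(4-methoxy-3-methylphenyl)butanoic acid
Conditions: H2 (4 atm), 10% Pd/C, AcOH, 60 °C
Reagents that add atoms: none
Why: Catalytic hydrogenolysis of the electron-rich aryl ketone (through the benzylic alcohol) gives the methylene, the usual second stage of a Haworth tetralone synthesis.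

Step 3
Reactants: 4 4-(4-methoxy-3-methylphenyl)butanoic acid
Product: 5 7-methoxy-6-methyl-1-tetralone
Conditions: Eaton's reagent (P2O5 in MeSO3H), 50 °C
Reagents that add atoms: none
Why: Intramolecular Friedel–Crafts acylation closes ring B at the open position ortho to the chain and para to the ring methyl, which places the new ketone (C4) on C3.

Step 4
Reactants: 5 7-methoxy-6-methyl-1-tetralone; 6 methylmagnesium bromide
Product: 8 6-methoxy-4,7-dimethyl-1,2-dihydronaphthalene, via tertiary alcohol 7 (not isolated)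
Conditions: MeMgBr, THF, 0 °C; then TsOH·H2O (cat.), toluene, 80 °C
Reagents that add atoms: none
Why: Grignard addition to the aryl ketone and acid-catalysed E1 dehydration of the tertiary benzylic alcohol give the conjugated endocyclic C4=C5 alkene with the C4 methyl group in place.

Step 5
Reactants: 8 6-methoxy-4,7-dimethyl-1,2-dihydronaphthalene
Product: 9 (4S,5R)-epoxide
Conditions: D-fructose-derived Shi ketone (30 mol %), KHSO5 (as 2KHSO5·KHSO4·K2SO4), K2CO3, Bu4NHSO4, MeCN–(MeO)2CH2–aq. Na2B4O7 buffer, 0 °C
Reagents that add atoms: potassium peroxymonosulfate, [K+].[O-]S(=O)(=O)OO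
Why: Shi epoxidation (dioxirane from the chiral ketone) of a trisubstituted aryl alkene should deliver oxygen through the spiro transition state to the face that makes C4 (S) and C5 (R), and the basic buffer protects the acid-labile benzylic epoxide.

Step 6
Reactants: 9 (4S,5R)-epoxide
Product: 11 (4R)-tertiary allylic alcohol, via hydroxy selenide 10 (not isolated)
Conditions: (PhSe)2, NaBH4, EtOH, rt; then 30% H2O2, pyridine, THF, 0 °C to rt
Reagents that add atoms: none
Why: Selenolate opens the epoxide by SN2 at the secondary C5 and the derived selenoxide undergoes syn-elimination toward C6 because C4 carries no hydrogen, so the C4 carbinol keeps its configuration (R only by a change of priorities) and the C5=C6 alkene is formed.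

Step 7
Reactants: 11 (4R)-tertiary allylic alcohol
Product: 13 all-cis (4S,5R,6R)-triol, via osmate ester 12 (not isolated)
Conditions: OsO4 (1.05 equiv), TMEDA, CH2Cl2, −78 °C; then aq. Na2SO3, THF, 40 °C
Reagents that add atoms: osmium tetroxide, O=[Os](=O)(=O)=O
Why: Hydrogen-bond-directed dihydroxylation in which the OsO4·TMEDA complex is bound by the tertiary allylic hydroxyl and adds to the C5=C6 face syn to it, which sets C6 (R) and C5 from C4.

Step 8
Reactants: 13 all-cis (4S,5R,6R)-triol
Product: 14 C6 TIPS ether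
Conditions: TIPSOTf (1.05 equiv), 2,6-lutidine, CH2Cl2, −78 °C
Reagents that add atoms: triisopropylsilyl trifluoromethanesulfonate, CC(C)[Si](OS(=O)(=O)C(F)(F)F)(C(C)C)C(C)C
Why: The silyl triflate takes the least hindered hydroxyl, C6–OH, since C5–OH is flanked by the quaternary C4 and C4–OH is tertiary, and the bulky TIPS group is chosen because it resists base-induced 1,2-migration in step 10.

Step 9
Reactants: 14 C6 TIPS ether
Product: 15 C4/C5 acetonide
Conditions: 2-methoxypropene, PPTS (cat.), CH2Cl2, 0 °C
Reagents that add atoms: 2-methoxypropene, COC(C)=C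
Why: Acid-catalysed acetonide formation on the cis C4/C5 diol masks C5–OH and turns the benzylic C4–OH into an ether, the form in which a dissolving metal cleaves a benzylic C–O bond reliably.

Step 10
Reactants: 15 C4/C5 acetonide
Product: 17 Birch enol ether, via ring-opened arene 16 (not isolated)
Conditions: Li, liquid NH3–THF, t-BuOH, −78 to −33 °C; then NH4Cl
Reagents that add atoms: none
Why: Birch reduction in which electron transfer first cleaves the benzylic C4–O bond (C4 becomes CH, a centre erased in step 13) and then reduces the anisole ring at its two unsubstituted positions C2 and C9, leaving the enol ether C1=C10 and the tetrasubstituted ring-fusion alkene C3=C8 while the non-benzylic C5 and C6 oxygens are untouched.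

Step 11
Reactants: 17 Birch enol ether
Product: 18 bicyclic ketal alcohol (C4/C10 epimers)
Conditions: HOCH2CH2OH, PPTS (cat.), CH2Cl2, 4 Å sieves, rt
Reagents that add atoms: ethylene glycol, OCCO
Why: Acid-catalysed exchange of the enol ether into the dioxolane (protonation at C10, capture of the oxocarbenium ion by the diol) keeps the alkene at C3=C8 because β,γ-unsaturated ketals are the stable isomers, but the proton reaches C10 with no bias from the remote ring B centres, so both C10 epimers are expected and are resolved at 20.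

Step 12
Reactants: 18 bicyclic ketal alcohol (C4/C10 epimers)
Product: 19 bicyclic C5 ketone (C4/C10 epimers)
Conditions: Dess–Martin periodinane, NaHCO3, CH2Cl2, 0 °C
Reagents that add atoms: none
Why: Dess–Martin oxidation of the secondary C5 alcohol under buffered, non-aqueous conditions leaves the ketal, the silyl ether and the alkene alone.

Step 13
Reactants: 19 bicyclic C5 ketone (C4/C10 epimers)
Product: 20 (6R,10R)-dienyl triflate
Conditions: KN(SiMe3)2, THF, −78 °C; PhNTf2, −78 to 0 °C; HPLC separation of the C10 epimers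
Reagents that add atoms: N-phenylbis(trifluoromethanesulfonimide), O=S(=O)(N(c1ccccc1)S(=O)(=O)C(F)(F)F)C(F)(F)F
Why: The base removes the C4 hydrogen, which is both α to the ketone and allylic, and O-sulfonylation of the resulting dienolate gives the dienyl triflate, which removes the C4 stereocentre so that C10 is the only variable left and the (10R) epimer is isolated.

Step 14
Reactants: 20 (6R,10R)-dienyl triflate
Product: 21 (6R,10R)-diene
Conditions: Pd(OAc)2 (cat.), PPh3, HCO2H, Et3N, DMF, 60 °C
Reagents that add atoms: none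
Why: Palladium-catalysed formate reduction of an enol triflate (oxidative addition, formate decarboxylation, reductive elimination) replaces OTf by H and leaves the C3=C8/C4=C5 diene.

Step 15
Reactants: 21 (6R,10R)-diene
Product: 22 (4R,5S,6R,10R)-diol
Conditions: OsO4 (cat.), NMO, acetone–H2O, 0 °C
Reagents that add atoms: N-methylmorpholine N-oxide, C[N+]1([O-])CCOCC1; water, O
Why: Catalytic OsO4 dihydroxylation takes the trisubstituted C4=C5 bond (the tetrasubstituted C3=C8 bond is too hindered) by syn addition on the face opposite the allylic C6 silyloxy group, giving C4 (R) and C5 (S) with both hydroxyls trans to O6.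

Step 16
Reactants: 22 (4R,5S,6R,10R)-diol
Product: 23 (4R,5S,6R,10R)-C5 mesylate
Conditions: MsCl, Et3N, CH2Cl2, −20 °C
Reagents that add atoms: methanesulfonyl chloride, CS(Cl)(=O)=O
Why: Sulfonylation through sulfene takes only the secondary C5 hydroxyl, the tertiary allylic C4 hydroxyl being too hindered.

Step 17
Reactants: 23 (4R,5S,6R,10R)-C5 mesylate
Product: 25 ten-membered 3,8-dione, via methoxy hydroperoxide 24 (not isolated)
Conditions: O3, CH2Cl2–MeOH, NaHCO3, −78 °C; then Me2S, −78 °C to rt
Reagents that add atoms: ozone, [O-][O+]=O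
Why: Ozone adds (3+2) to the electron-rich tetrasubstituted C3=C8 alkene, the primary ozonide fragments into a ketone and a carbonyl oxide, methanol traps the latter as the α-methoxy hydroperoxide 24 and Me2S reduces it, so C3 and C8 both end as ketones (Criegee mechanism). The closest known reaction is the ozonolysis of the ring-fusion alkene of Birch-derived octalins to cyclodecane-1,6-diones. No ring is closed by bond formation: the cleaved bond is common to rings A and B, so cutting it merges the two six-membered rings into the ten-membered ring. No stereocentre is formed, and C4, C5, C6 and C10 are spectators whose configuration was fixed in the rigid bicycle. The step needs chemoselectivity only, and the substrate provides it: C3=C8 is the sole C=C bond, C1 is a ketal so that no enol or conjugated isomer can form, and −78 °C, NaHCO3 and reductive work-up protect the tertiary C4 carbinol from oxidative C3–C4 cleavage.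

Step 18
Reactants: 25 ten-membered 3,8-dione
Product: 26 4,5-epoxy 3,8-dione
Conditions: K2CO3, MeOH, 0 °C
Reagents that add atoms: none
Why: Intramolecular Williamson reaction (3-exo-tet) in which the C4 alkoxide displaces the C5 mesylate with inversion, turning the cis-diol relationship made in ring B into the trans 4,5-epoxide with C4 (S) and C5 (R), while the absence of a hydrogen on C4 rules out elimination toward the C3 ketone.

Step 19
Reactants: 26 4,5-epoxy 3,8-dione
Product: 27 C6 alcohol
Conditions: HF·pyridine, pyridine, THF, 0 °C to rt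
Reagents that add atoms: none
Why: Fluoride cleaves the Si–O bond under buffered acidic conditions, which avoid the Payne rearrangement and the retro-aldol reaction open to a C6 alkoxide and leave the dioxolane intact.

Step 20
Reactants: 28 bromopyruvic acid
Product: 29 acetoxypyruvic acid
Conditions: KOAc (2.2 equiv), acetone, rt; then cold 1 M HCl
Reagents that add atoms: potassium acetate, CC(=O)[O-].[K+]
Why: SN2 displacement of bromide from the α-bromo ketone by acetate, the second equivalent of acetate only neutralising the carboxylic acid.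

Step 21
Reactants: 27 C6 alcohol; 29 acetoxypyruvic acid
Product: 30 C6 acetoxypyruvate
Conditions: DCC, DMAP (cat.), CH2Cl2, −20 °C
Reagents that add atoms: none
Why: Steglich esterification in which the carbodiimide activates the α-keto acid and DMAP transfers the acyl group to the C6 hydroxyl under conditions too mild for epoxide opening or Payne rearrangement.

Step 22
Reactants: 30 C6 acetoxypyruvate
Product: 32 8-oxo butenolide, via aldol adduct 31 (not isolated)
Conditions: Et3N, CH2Cl2, −20 to 0 °C; then MsCl, Et3N, 0 °C to rt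
Reagents that add atoms: none
Why: Intramolecular aldol condensation in which the C8 ketone enolises toward C7, the only α-carbon that can reach the tethered and highly electrophilic α-keto ester carbonyl C11 (five-membered lactone ring), and E1cB loss of the sulfonylated C11 oxygen gives the tetrasubstituted C7=C11 butenolide without touching C6.

Step 23
Reactants: 32 8-oxo butenolide
Product: 33 (8R)-alcohol
Conditions: (S)-2-methyl-CBS-oxazaborolidine, catecholborane, toluene–CH2Cl2, −78 °C
Reagents that add atoms: none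
Why: Corey–Bakshi–Shibata reduction in which, with the alkenyl carbon C7 as the large group, the (S)-oxazaborolidine directs hydride to the face that gives C8 (R), and the conjugated C8 carbonyl is reduced before the non-conjugated C3 ketone shielded by the quaternary C4.

Step 24
Reactants: 34 4-methylfuran-2(5H)-one
Product: 37 4-methoxybenzyl (Z)-4-acetoxy-3-methylbut-2-enoate, via potassium carboxylate 35 (not isolated), via hydroxy ester 36 (not isolated)
Conditions: KOH (1 equiv), MeOH–H2O, rt; evaporate; 4-methoxybenzyl chloride, Bu4NI (cat.), DMF, 0 °C; then Ac2O, pyridine, DMAP (cat.), 0 °C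
Reagents that add atoms: potassium hydroxide, [K+].[OH-]; 4-methoxybenzyl chloride, COc1ccc(CCl)cc1; acetic anhydride, CC(=O)OC(C)=O
Why: Saponification opens the butenolide with the Z geometry fixed by the ring, SN2 alkylation of the carboxylate protects the acid, and immediate acetylation of the primary alcohol prevents relactonisation.

Step 25
Reactants: 37 4-methoxybenzyl (Z)-4-acetoxy-3-methylbut-2-enoate
Product: 38 (Z)-4-acetoxy-3-methylbut-2-enoic acid
Conditions: TFA, anisole, CH2Cl2, 0 °C
Reagents that add atoms: none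
Why: Acidolysis of the 4-methoxybenzyl ester (SN1, cation trapped by anisole) frees the acid without touching the acetate or the Z alkene.

Step 26
Reactants: 33 (8R)-alcohol; 38 (Z)-4-acetoxy-3-methylbut-2-enoic acid
Product: 39 C8 ester ketal
Conditions: DCC, DMAP (cat.), CH2Cl2, 0 °C
Reagents that add atoms: none
Why: Steglich esterification of the allylic C8 alcohol proceeds with retention at C8, and carbodiimide activation with catalytic DMAP at 0 °C is mild enough to keep the Z-enoate geometry.

Step 27
Reactants: 39 C8 ester ketal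
Product: 40 CNP0274470.1
Conditions: PPTS (cat.), acetone–H2O, 45 °C
Reagents that add atoms: water, O
Why: Acid-catalysed hydrolysis of the dioxolane releases the C1 ketone last, so the 1,3-diketone and its epimerisable C10 neighbour never meet base, and PPTS is too weak to open the epoxy ketone or cleave the esters.

**Compound list**
1 | 2-methylanisole | COc1ccccc1C | starting material
2 | succinic anhydride | O=C1CCC(=O)O1 | starting material
3 | 4-(4-methoxy-3-methylphenyl)-4-oxobutanoic acid | COc1ccc(cc1C)C(=O)CCC(=O)O | intermediate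
4 | 4-(4-methoxy-3-methylphenyl)butanoic acid | COc1ccc(cc1C)CCCC(=O)O | intermediate
5 | 7-methoxy-6-methyl-3,4-dihydronaphthalen-1(2H)-one | COc1cc2C(=O)CCCc2cc1C | intermediate
6 | methylmagnesium bromide | C[Mg]Br | starting material
7 | 7-methoxy-1,6-dimethyl-1,2,3,4-tetrahydronaphthalen-1-ol (racemic) | COc1cc2c(cc1C)CCCC2(C)O | intermediate (not isolated)
8 | 6-methoxy-4,7-dimethyl-1,2-dihydronaphthalene | COc1cc2c(cc1C)CCC=C2C | intermediate
9 | (1aR,7bS)-6-methoxy-5,7b-dimethyl-1a,2,3,7b-tetrahydronaphtho[1,2-b]oxirene; C4 (S), C5 (R) | COc1cc2c(cc1C)CC[C@H]3O[C@@]23C | intermediate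
10 | (1S,2S)-7-methoxy-1,6-dimethyl-2-(phenylselanyl)-1,2,3,4-tetrahydronaphthalen-1-ol | COc1cc2c(cc1C)CC[C@H]([Se]c3ccccc3)[C@@]2(C)O | intermediate (not isolated)
11 | (1R)-7-methoxy-1,6-dimethyl-1,4-dihydronaphthalen-1-ol; C4 (R) | COc1cc2c(cc1C)CC=C[C@@]2(C)O | intermediate
12 | cyclic C5,C6 dioxo-osmate ester of triol 13, TMEDA chelate | COc1cc2c(cc1C)C[C@H]3O[Os](=O)(=O)O[C@H]3[C@@]2(C)O.CN(C)CCN(C)C | intermediate (not isolated)
13 | (1S,2R,3R)-7-methoxy-1,6-dimethyl-1,2,3,4-tetrahydronaphthalene-1,2,3-triol, all-cis; (4S,5R,6R) | COc1cc2c(cc1C)C[C@@H](O)[C@@H](O)[C@@]2(C)O | intermediate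
14 | (1S,2R,3R)-7-methoxy-1,6-dimethyl-3-(triisopropylsilyloxy)-1,2,3,4-tetrahydronaphthalene-1,2-diol | COc1cc2c(cc1C)C[C@@H](O[Si](C(C)C)(C(C)C)C(C)C)[C@@H](O)[C@@]2(C)O | intermediate
15 | C4,C5-O-isopropylidene derivative of 14; (4S,5R,6R) | COc1cc2c(cc1C)C[C@@H](O[Si](C(C)C)(C(C)C)C(C)C)[C@H]3OC(C)(C)O[C@@]23C | intermediate
16 | (2S,3R)-7-methoxy-1,6-dimethyl-3-(triisopropylsilyloxy)-1,2,3,4-tetrahydronaphthalen-2-ol, C4 epimers; (5S,6R) | COc1cc2c(cc1C)C[C@@H](O[Si](C(C)C)(C(C)C)C(C)C)[C@@H](O)C2C | intermediate (not isolated)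
17 | (2S,3R)-7-methoxy-1,6-dimethyl-3-(triisopropylsilyloxy)-1,2,3,4,5,8-hexahydronaphthalen-2-ol, C4 epimers; enol ether C1=C10, alkene C3=C8 | COC1=C(C)CC2=C(C1)C(C)[C@H](O)[C@H](O[Si](C(C)C)(C(C)C)C(C)C)C2 | intermediate
18 | bicyclic ketal alcohol, (5S,6R), C4 and C10 epimers: ring A = C1 (1,3-dioxolane ketal), C2H2, C3=C8, C9H2, C10H(CH3); ring B = C4H(CH3), C5H(OH), C6H(OTIPS), C7H2 | CC1CC2=C(CC13OCCO3)C(C)[C@H](O)[C@H](O[Si](C(C)C)(C(C)C)C(C)C)C2 | intermediate
19 | bicyclic C5 ketone of 18, (6R), C4 and C10 epimers | CC1CC2=C(CC13OCCO3)C(C)C(=O)[C@H](O[Si](C(C)C)(C(C)C)C(C)C)C2 | intermediate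
20 | (6R,10R)-dienyl triflate: C1 dioxolane, C3=C8 and C4=C5, C4 methyl, C5 OTf, C6 OTIPS, C10 methyl | C[C@@H]1CC2=C(CC13OCCO3)C(C)=C(OS(=O)(=O)C(F)(F)F)[C@H](O[Si](C(C)C)(C(C)C)C(C)C)C2 | intermediate
21 | (6R,10R)-diene: as 20 with H on C5 | C[C@@H]1CC2=C(CC13OCCO3)C(C)=C[C@H](O[Si](C(C)C)(C(C)C)C(C)C)C2 | intermediate
22 | (4R,5S,6R,10R)-diol: C4(OH)(CH3) and C5-OH cis to each other and trans to C6-OTIPS, C3=C8, C1 dioxolane | C[C@@H]1CC2=C(CC13OCCO3)[C@@](C)(O)[C@@H](O)[C@H](O[Si](C(C)C)(C(C)C)C(C)C)C2 | intermediate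
23 | (4R,5S,6R,10R)-C5 methanesulfonate of 22 | C[C@@H]1CC2=C(CC13OCCO3)[C@@](C)(O)[C@@H](OS(C)(=O)=O)[C@H](O[Si](C(C)C)(C(C)C)C(C)C)C2 | intermediate
24 | (4S,5S,6R,10R)-1,1-(ethylenedioxy)-8-hydroperoxy-4-hydroxy-8-methoxy-5-(methanesulfonyloxy)-4,10-dimethyl-6-(triisopropylsilyloxy)cyclodecan-3-one, C8 epimers | C[C@@H]1CC(OC)(OO)C[C@@H](O[Si](C(C)C)(C(C)C)C(C)C)[C@H](OS(C)(=O)=O)[C@](C)(O)C(=O)CC13OCCO3 | intermediate (not isolated)
25 | (4S,5S,6R,10R)-1,1-(ethylenedioxy)-4-hydroxy-5-(methanesulfonyloxy)-4,10-dimethyl-6-(triisopropylsilyloxy)cyclodecane-3,8-dione | C[C@@H]1CC(=O)C[C@@H](O[Si](C(C)C)(C(C)C)C(C)C)[C@H](OS(C)(=O)=O)[C@](C)(O)C(=O)CC13OCCO3 | intermediate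
26 | (4S,5R,6R,10R)-4,5-epoxy-1,1-(ethylenedioxy)-4,10-dimethyl-6-(triisopropylsilyloxy)cyclodecane-3,8-dione (trans epoxide) | C[C@@H]1CC(=O)C[C@@H](O[Si](C(C)C)(C(C)C)C(C)C)[C@H]2O[C@]2(C)C(=O)CC13OCCO3 | intermediate
27 | (4S,5R,6R,10R)-4,5-epoxy-1,1-(ethylenedioxy)-6-hydroxy-4,10-dimethylcyclodecane-3,8-dione | C[C@@H]1CC(=O)C[C@@H](O)[C@H]2O[C@]2(C)C(=O)CC13OCCO3 | intermediate
28 | 3-bromo-2-oxopropanoic acid (bromopyruvic acid) | OC(=O)C(=O)CBr | starting material
29 | 3-acetoxy-2-oxopropanoic acid (acetoxypyruvic acid) | CC(=O)OCC(=O)C(=O)O | intermediate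
30 | 6-O-(3-acetoxy-2-oxopropanoyl) ester of 27; (4S,5R,6R,10R) | C[C@@H]1CC(=O)C[C@@H](OC(=O)C(=O)COC(C)=O)[C@H]2O[C@]2(C)C(=O)CC13OCCO3 | intermediate
31 | (4S,5R,6R,10R)-13-acetoxy-4,5-epoxy-1,1-(ethylenedioxy)-11-hydroxy-3,8-dioxogermacran-12,6-olide, C7 and C11 epimers | C[C@@H]1CC(=O)C2[C@@H](OC(=O)C2(O)COC(C)=O)[C@H]3O[C@]3(C)C(=O)CC14OCCO4 | intermediate (not isolated)
32 | (4S,5R,6R,10R)-13-acetoxy-4,5-epoxy-1,1-(ethylenedioxy)-3,8-dioxogermacr-7(11)-en-12,6-olide | C[C@@H]1CC(=O)C2=C(COC(C)=O)C(=O)O[C@H]2[C@H]3O[C@]3(C)C(=O)CC14OCCO4 | intermediate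
33 | (4S,5R,6R,8R,10R)-13-acetoxy-4,5-epoxy-1,1-(ethylenedioxy)-8-hydroxy-3-oxogermacr-7(11)-en-12,6-olide | C[C@@H]1C[C@@H](O)C2=C(COC(C)=O)C(=O)O[C@H]2[C@H]3O[C@]3(C)C(=O)CC14OCCO4 | intermediate
34 | 4-methylfuran-2(5H)-one | CC1=CC(=O)OC1 | starting material
35 | potassium (Z)-4-hydroxy-3-methylbut-2-enoate | [K+].[O-]C(=O)/C=C(/C)CO | intermediate (not isolated)
36 | 4-methoxybenzyl (Z)-4-hydroxy-3-methylbut-2-enoate | COc1ccc(COC(=O)/C=C(/C)CO)cc1 | intermediate (not isolated)
37 | 4-methoxybenzyl (Z)-4-acetoxy-3-methylbut-2-enoate | COc1ccc(COC(=O)/C=C(/C)COC(C)=O)cc1 | intermediate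
38 | (Z)-4-acetoxy-3-methylbut-2-enoic acid | OC(=O)/C=C(/C)COC(C)=O | intermediate
39 | (4S,5R,6R,8R,10R)-13-acetoxy-8-[(Z)-4-acetoxy-3-methylbut-2-enoyloxy]-4,5-epoxy-1,1-(ethylenedioxy)-3-oxogermacr-7(11)-en-12,6-olide | C[C@@H]1C[C@@H](OC(=O)/C=C(/C)COC(C)=O)C2=C(COC(C)=O)C(=O)O[C@H]2[C@H]3O[C@]3(C)C(=O)CC14OCCO4 | intermediate
40 | CNP0274470.1: (4S,5R,6R,8R,10R)-13-acetoxy-8-[(Z)-4-acetoxy-3-methylbut-2-enoyloxy]-4,5-epoxy-1,3-dioxogermacr-7(11)-en-12,6-olide | CC(=O)OCC1=C2[C@@H](OC1=O)[C@H]1O[C@]1(C)C(=O)CC(=O)[C@H](C)C[C@H]2OC(=O)/C=C(/C)COC(C)=O | target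

Total step count: 27. Longest linear sequence: 24 steps (steps 1–19, 21–23, 26 and 27, from 2-methylanisole).

**Steps most likely to fail**

First, step 22. The C7 enolate may lose the C6 acyloxy group by β-elimination, or the keto ester may enolise at C13, faster than the aldol ring closure. The fallback sets out from 27 and takes the acyl leaving group out of the bond-forming stage. Alcohol 27 is treated with iPr2Si(OTf)2 and 2,6-lutidine to give the cyclic silylene enol ether F1, in which the six-membered O6–Si–O8 ring holds the enol double bond at C7=C8. A Mukaiyama aldol addition of F1 to methyl 3-acetoxy-2-oxopropanoate (Sc(OTf)3 cat., CH2Cl2, −78 °C), followed by HF·pyridine, gives the methyl ester aldol adduct F2. F2 lactonises under PPTS to the aldol adduct 31, where the route is rejoined; 31 is dehydrated as in the second stage of step 22.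

Second, step 11. The proton is delivered to C10 with no facial preference, and the two epimers differ only at a centre far from C6 in a flat bicycle, so separation at 20 may fail. The fallback sets out from 19 and carries the pair together through steps 13 to 17. This gives 20 with the (10S)-dienyl triflate F3, 21 with the (10S)-diene F4, 22 with the (10S)-diol F5, 23 with the (10S)-mesylate F6, 24 with the (10S)-methoxy hydroperoxide F7, and 25 with the (10S)-diketone F8. In the ten-membered ring C10 and the C4–C6 array share one ring, so the two are ring diastereomers with different conformations and should separate by chromatography or crystallisation. The route is rejoined at 25.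

Third, step 23. Hydride may be delivered to the other face of the C8 carbonyl if the oxazaborolidine and the ring conformation are mismatched, giving the (8S) alcohol. The fallback sets out from 32. The (8S)-alcohol F9 (made on purpose with the (R)-oxazaborolidine if that pairing proves the selective one) is esterified with acid 38 under Mitsunobu conditions (PPh3, DIAD, toluene, 0 °C). This inverts C8 and gives 39 directly, where the route is rejoined.

**Further compounds**
F1 | step 22 | cyclic diisopropylsilylene enol ether of 27 (O6–Si(iPr)2–O–C8=C7) | C[C@@H]1CC2=C[C@@H](O[Si](C(C)C)(C(C)C)O2)[C@H]3O[C@]3(C)C(=O)CC14OCCO4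
F2 | step 22 | methyl ester aldol adduct (C7–C11 bond, C11 hydroxyl, C6 hydroxyl free; C7 and C11 epimers) | C[C@@H]1CC(=O)C(C(O)(COC(C)=O)C(=O)OC)[C@@H](O)[C@H]2O[C@]2(C)C(=O)CC13OCCO3
F3 | step 11 | (6R,10S)-dienyl triflate, C10 epimer of 20 | C[C@H]1CC2=C(CC13OCCO3)C(C)=C(OS(=O)(=O)C(F)(F)F)[C@H](O[Si](C(C)C)(C(C)C)C(C)C)C2
F4 | step 11 | (6R,10S)-diene, C10 epimer of 21 | C[C@H]1CC2=C(CC13OCCO3)C(C)=C[C@H](O[Si](C(C)C)(C(C)C)C(C)C)C2
F5 | step 11 | (4R,5S,6R,10S)-diol, C10 epimer of 22 | C[C@H]1CC2=C(CC13OCCO3)[C@@](C)(O)[C@@H](O)[C@H](O[Si](C(C)C)(C(C)C)C(C)C)C2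
F6 | step 11 | (4R,5S,6R,10S)-mesylate, C10 epimer of 23 | C[C@H]1CC2=C(CC13OCCO3)[C@@](C)(O)[C@@H](OS(C)(=O)=O)[C@H](O[Si](C(C)C)(C(C)C)C(C)C)C2
F7 | step 11 | (4S,5S,6R,10S)-methoxy hydroperoxide, C10 epimer of 24 | C[C@H]1CC(OC)(OO)C[C@@H](O[Si](C(C)C)(C(C)C)C(C)C)[C@H](OS(C)(=O)=O)[C@](C)(O)C(=O)CC13OCCO3
F8 | step 11 | (4S,5S,6R,10S)-diketone, C10 epimer of 25 | C[C@H]1CC(=O)C[C@@H](O[Si](C(C)C)(C(C)C)C(C)C)[C@H](OS(C)(=O)=O)[C@](C)(O)C(=O)CC13OCCO3
F9 | step 23 | (4S,5R,6R,8S,10R)-alcohol, C8 epimer of 33 | C[C@@H]1C[C@H](O)C2=C(COC(C)=O)C(=O)O[C@H]2[C@H]3O[C@]3(C)C(=O)CC14OCCO4
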